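The data come from a simulation for an exercise, noise included.

0.132 /min is the number to begin from, and you read it from the substrate left at 10.0 min in the eta, alpha and zeta runs: 28%, 25% and 27% of the charge, with 15 mM, 16 mM and 18 mM of solid reagent.

| setting | eta | alpha | zeta | ash | elm | oak |
|---|---|---|---|---|---|---|
| substrate | 20 mM | 20 mM | 20 mM | 20 mM | 20 mM | 20 mM |
| solid reagent | 15 mM | 16 mM | 18 mM | 14.0 mM | 17.0 mM | 20.0 mM |
| remark | run made earlier | run made earlier | run made earlier |  |  |  |
| time |  |  |  | 15 min | 15 min | 15 min |

| run | time / min | target / % | substrate / % | tight pair / % | isomer of the product / % | loose pair / % |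
|---|---|---|---|---|---|---|
| eta | 0.833 | 0 | 88 | 0 | 13 | 4 |
| eta | 1.50 | 0 | 84 | 0 | 18 | 1 |
| eta | 3.00 | 2 | 69 | 0 | 33 | 0 |
| eta | 6.00 | 0 | 46 | 0 | 52 | 3 |
| eta | 10.0 | 0 | 28 | 1 | 74 | 0 |
| alpha | 0.833 | 0 | 92 | 2 | 10 | 1 |
| alpha | 1.50 | 1 | 82 | 1 | 17 | 0 |
| alpha | 3.00 | 0 | 69 | 4 | 32 | 1 |
| alpha | 6.00 | 0 | 45 | 1 | 53 | 0 |
| alpha | 10.0 | 0 | 25 | 0 | 75 | 0 |
| zeta | 2.00 | 1 | 77 | 0 | 23 | 0 |
| zeta | 4.00 | 1 | 61 | 0 | 40 | 0 |
| zeta | 6.00 | 1 | 46 | 0 | 52 | 1 |
| zeta | 8.00 | 0 | 33 | 0 | 67 | 0 |
| zeta | 10.0 | 1 | 27 | 0 | 70 | 1 |

(scatter of a reading: 1.5 percentage points)

- as a solid, counted per litre of solution: solid reagent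
- the numbers in the tables scatter with a standard deviation of 1.5 percentage points
- steps that have been proposed: solid reagent <-> partner; partner + tight pair <-> target; substrate <-> tight pair; tight pair <-> loose pair; partner + loose pair -> isomer of the product
- at the start none of the solid reagent is in solution

- which of these there is most of at the end, counted by the substrate in it, ash (isomer of the product / substrate / target / tight pair / loose pair)
- which of these there is most of at the end, counted by the substrate in it, elm (isomer of the product / substrate / target / tight pair / loose pair)
- which of these there is most of at the end, counted by the substrate in it, oak (isomer of the product / substrate / target / tight pair / loose pair)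
- amount of the one of these that there is most of at the end, in percent of the substrate charged, ash
- amount of the one of these that there is most of at the end, in percent of the substrate charged, elm
- amount of the one of these that there is most of at the end, in percent of the substrate charged, oak

Build the flask up one process at a time. Take first the main step, substrate turning into tight pair, as the rate-limiting step: the three runs read 46%, 45% and 46% of substrate at 6.00 min, the same within a scatter of 1.5 percentage points, so you let substrate decay first order at that constant, and at 15 min this estimate puts 86.2% of the charge past the substrate.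

Now add the capture, partner plus loose pair giving isomer, which spends one partner per substrate, so the isomer cannot pass the ratio of reagent charge to substrate charge: 70.0% in ash, 85.0% in elm and 100% in oak. The eta run last reads 74% of isomer against its ratio of 75.0%.

Then add the rest. In the eta run the isomer already reads 13% at 0.833 min, against 10.4% from the first-order line, so this reading shows no delay from dissolving. At the last eta reading target, tight pair and loose pair stand at 0%, 1% and 0%, so I give them no share of the balance.

Joining the two ends, I take the lesser of the charge ratio and the delivered fraction, which gives 70.0% of isomer for ash, and I call this the lower ceiling. For elm it is 85.0% and for oak 86.2%, so in this estimate solid reagent is the limiting reagent in ash and, narrowly, in elm.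

The forecast names isomer of the product as the largest in ash, isomer of the product in elm and isomer of the product in oak, at 70% (66% to 74%), 83% (78% to 87%) and 86% (82% to 90%). It matches my ceilings for ash and oak and stands lower for elm, on the ground that “capture slows as the partner runs out”.

The flasks give isomer as the largest each time, at 70.0% in ash, 85.0% in elm and 85.5% in oak, against lower ceilings of 70.0%, 85.0% and 86.2%.

    solid reagent ⇌ partner, rate k1*(cs1 - [partner]) while solid is left; crystals form when [partner] > cs1 (solubility = 11.0 mM, k = 0.670 /min)
    partner + tight pair ⇌ target (K = 240 /M, k = 1.90 × 10⁵ /M/min)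
    substrate ⇌ tight pair (K = 0.0170, k = 0.160 /min)
    tight pair ⇌ loose pair (K = 2.60, k = 40.0 /min)
    partner + loose pair → isomer of the product (k = 3.10 × 10⁵ /M/min)

In oak at 15.0 min, the half-life of substrate by the forward rate of its step is 4.3 min, while that of tight pair by its forward conversion into loose pair is 1.0 s. At that time oak holds 0.0476% of tight pair beside 14.4% of substrate. For the flask oak left until 4.0 min, the lower ceiling is 41.1%, and that flask holds 39.8% of isomer.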